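**Retrosynthetic overview**

1. Labels: dioxane ring O1–O2–C3–C4–C5–C6; lactone C1(=O)–C2 on C3 and lactone O on C4; chain C1′–C9′. The strategy rests on C6 of the 1,2-dioxane ring. This fully substituted carbon carries O1, a methyl group and the nine-carbon arylalkyl chain, and lies 1,3 to quaternary C4 (CH3, lactone O). It has the oxidation level of a methyl ketone and is treated as a peroxyketal carbon.
2. The chain is cut at C2′–C3′ (cross-metathesis with 4-(oct-7-enyl)phenol, then diimide). It is cut again at C6–C1′ (allylsilane plus the endocyclic peroxycarbenium ion O1=C6 of the finished dioxane–lactone core).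
3. The methoxy peroxyketal core opens at O2–C3 (intramolecular peroxide conjugate addition) and at C6 (methanol capture of the carbonyl oxide from a methallyl group). This leads back to (S)-5-methyl-5-methallylbutenolide.
4. The butenolide comes from Z-selective olefination and lactonisation of an α-silyloxy aldehyde. That aldehyde derives from the enantioselective ene adduct of methyl pyruvate and isobutene, which sets C4.
5. Ring order: the lactone ring (as butenolide) first, then the 1,2-dioxane closed onto it, and no ring after that. C3 follows from C4, and C6 follows from the bicyclic core.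

Key step: step 8

Assumption: the (S,S)-t-Bu-box ligand (2,2′-isopropylidenebis[(4S)-4-tert-butyl-2-oxazoline]) is taken to leave the si face of chelated methyl pyruvate open, which leads to the S alcohol; if the sense were the reverse, the equally available (R,R) ligand would be used and nothing else would change.

Handling remark: compounds 12 onward are organic peroxides and are concentrated cold, on modest scale and behind a shield.

**Step 1**
Reactants: 1 methyl pyruvate; 2 isobutene
Product: 3 methyl (S)-2-hydroxy-2,4-dimethylpent-4-enoate
Conditions: [Cu((S,S)-t-Bu-box)](SbF6)2 (10 mol %), 2 (excess, condensed in), CH2Cl2, sealed tube, rt→40 °C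
Reagents that add atoms: none
Why: Catalytic enantioselective carbonyl-ene reaction in which the pyruvate chelates the divalent copper centre through both carbonyl oxygens in a square-planar complex, the tert-butyl groups cover the re face of the ketone, and isobutene adds to the si face with transfer of an allylic hydrogen, which should set the future C4 as S.

**Step 2**
Reactants: 3 methyl (S)-2-hydroxy-2,4-dimethylpent-4-enoate
Product: 4 methyl (S)-2,4-dimethyl-2-(triethylsilyloxy)pent-4-enoate
Conditions: Et3SiOTf, 2,6-lutidine, CH2Cl2, 0 °C
Reagents that add atoms: triethylsilyl trifluoromethanesulfonate, CC[Si](CC)(CC)OS(=O)(=O)C(F)(F)F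
Why: O-silylation with a silyl triflate is strong enough for a tertiary α-hydroxy ester, and the TES ether keeps the hydroxyl out of the hydride and carbanion steps that follow without touching the stereocentre.

**Step 3**
Reactants: 4 methyl (S)-2,4-dimethyl-2-(triethylsilyloxy)pent-4-enoate
Product: 6 (S)-2,4-dimethyl-2-(triethylsilyloxy)pent-4-enal, via aluminium hemiacetal 5 (not isolated)
Conditions: i-Bu2AlH (1.1 equiv), CH2Cl2, −78 °C; aq potassium sodium tartrate
Reagents that add atoms: none
Why: Partial ester reduction with diisobutylaluminium hydride, in which the hindered α-silyloxy ester gives tetrahedral adduct 5 that persists at −78 °C and releases the aldehyde only on hydrolysis, while the quaternary α-carbon cannot epimerise.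

**Step 4**
Reactants: 6 (S)-2,4-dimethyl-2-(triethylsilyloxy)pent-4-enal; 7 methyl bis(2,2,2-trifluoroethyl)phosphonoacetate
Product: 8 methyl (2Z,4S)-4,6-dimethyl-4-(triethylsilyloxy)hepta-2,6-dienoate
Conditions: 7, KN(SiMe3)2, 18-crown-6, THF, −78 °C
Reagents that add atoms: none
Why: Still–Gennari variant of the Horner–Wadsworth–Emmons olefination, in which the electron-poor phosphonate with a dissociated potassium ion eliminates quickly from the kinetic adduct and should give the Z enoate that ring closure requires.

**Step 5**
Reactants: 8 methyl (2Z,4S)-4,6-dimethyl-4-(triethylsilyloxy)hepta-2,6-dienoate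
Product: 10 (S)-5-methyl-5-(2-methylallyl)furan-2(5H)-one, via hydroxy enoate 9 (not isolated)
Conditions: 2 M aq HCl, THF, rt
Reagents that add atoms: none
Why: Acid hydrolysis of the silyl ether frees tertiary alcohol 9, whose hydroxyl is held next to the ester by the Z alkene and lactonises at once (5-exo-trig acyl substitution, loss of methanol), while dilute acid at room temperature leaves the 1,1-disubstituted alkene alone.

**Step 6**
Reactants: 10 (S)-5-methyl-5-(2-methylallyl)furan-2(5H)-one
Product: 12 (5S)-5-(2-hydroperoxy-2-methoxypropyl)-5-methylfuran-2(5H)-one (both ketal epimers), via carbonyl oxide 11 (not isolated)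
Conditions: O3 (to the Sudan Red 7B end point), CH2Cl2/MeOH, −78 °C; Ar purge, no reductant; concentrated below 20 °C
Reagents that add atoms: ozone, [O-][O+]=O; methanol, CO
Why: Ozonolysis in a participating solvent (Criegee mechanism), in which ozone takes the electron-rich 1,1-disubstituted alkene far faster than the conjugated butenolide alkene, the primary ozonide splits towards the more substituted carbonyl oxide 11 and formaldehyde, and methanol traps 11 as the α-methoxy hydroperoxide, whose uncontrolled ketal centre is erased in step 8.

**Step 7**
Reactants: 12 (5S)-5-(2-hydroperoxy-2-methoxypropyl)-5-methylfuran-2(5H)-one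
Product: 13 (3S,4S)-6-methoxy-4,6-dimethyl-1,2-dioxane cis-fused at C3–C4 to the γ-butyrolactone (both C6 epimers)
Conditions: Et2NH (0.5 equiv), CF3CH2OH, 0 °C→rt
Reagents that add atoms: none
Why: Intramolecular oxa-Michael addition of the hydroperoxide (6-exo-trig), in which the peroxide oxygen tethered to C4 can reach C3 of the butenolide only from the face bearing the C4–C5 bond, so the 5,6-system is cis-fused and C3 is set as S by C4, while the weak amine in an acidic hydrogen-bonding solvent protonates the enolate quickly and limits Kornblum–DeLaMare cleavage.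

**Step 8**
Reactants: 13 cis-fused 6-methoxy peroxyketal lactone (both C6 epimers); 14 allyltrimethylsilane
Product: 16 (3S,4S,6R)-6-allyl-4,6-dimethyl-1,2-dioxane cis-fused at C3–C4 to the γ-butyrolactone (allyl cis to the lactone oxygen), via peroxycarbenium ion 15 (not isolated)
Conditions: 14 (3 equiv), SnCl4 (1.1 equiv, added last), CH2Cl2, −78 °C; aq NaHCO3 quench at −78 °C
Reagents that add atoms: none
Why: SnCl4 binds and removes the exocyclic methoxy group, so both C6 epimers collapse to the same endocyclic peroxycarbenium ion 15 (O1=C6, O1–O2 bond and ring intact), which allyltrimethylsilane attacks through its terminal carbon (SE2′) before chloride takes the silyl group from the β-silyl cation. The closest known reaction is the Hosomi–Sakurai allylation of 3-alkoxy-1,2-dioxanes and 3-alkoxy-1,2-dioxolanes, ketal-derived members included, applied here to a lactone-fused member of that class. No ring is closed: only the C6–C1′ bond forms, and the dioxane made in step 7 is carried through as the cation. C6 is set by the substrate: the half-chair of 15 with the C4 methyl and the C3–C2 bond pseudoequatorial and the C4 lactone oxygen pseudoaxial (also the better electrostatic position for a C–O dipole near a cation) should dominate, and chair-like axial attack on it comes from the face syn to that oxygen, which is predicted to place the allyl group cis to the lactone oxygen and the C6 methyl cis to the C4 methyl (6R), whereas the flipped half-chair would force attack syn to an axial C4 methyl. The step needs exocyclic rather than endocyclic C–O ionisation, which is secured by the lower basicity of peroxide oxygen and by ready re-closure of any ring-opened ion through its tethered peroxide, and it needs the O–O bond and lactone to survive, which is secured by −78 °C, premixing with excess silane and a lactone carbonyl that does not react with the Lewis acid in the cold. Any 6S epimer should be removable by chromatography here, before the chain fragment is spent.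

**Step 9**
Reactants: 17 4-methoxyphenylmagnesium bromide; 18 8-bromo-1-octene
Product: 19 1-methoxy-4-(oct-7-en-1-yl)benzene
Conditions: Li2CuCl4 (3 mol %), THF, 0 °C→rt
Reagents that add atoms: none
Why: Kochi-type copper-catalysed cross-coupling of an aryl Grignard reagent with a primary alkyl bromide, in which the remote terminal alkene is a spectator.

**Step 10**
Reactants: 19 1-methoxy-4-(oct-7-en-1-yl)benzene
Product: 21 4-(oct-7-en-1-yl)phenol, via sodium phenolate 20 (not isolated)
Conditions: EtSNa, DMF, 130 °C, Ar; then 1 M aq HCl
Reagents that add atoms: none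
Why: SN2 demethylation of the aryl methyl ether by the soft thiolate in a dipolar aprotic solvent, under non-acidic conditions in which an unactivated terminal alkene neither migrates nor adds HX.

**Step 11**
Reactants: 16 (3S,4S,6R)-6-allyl dioxane lactone; 21 4-(oct-7-en-1-yl)phenol
Product: 22 dehydro-plakortolide F, the (3S,4S,6R) dioxane lactone bearing a 9-(4-hydroxyphenyl)non-2-en-1-yl chain at C6 (E isomer expected to prevail; geometry irrelevant)
Conditions: second-generation Hoveyda–Grubbs catalyst (5 mol %), 21 (3 equiv), 1,4-benzoquinone (10 mol %), CH2Cl2, 40 °C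
Reagents that add atoms: none
Why: Olefin cross-metathesis of two terminal (type 1) alkenes, in which an excess of the cheap phenol drives 16 into the cross product, the homodimer of 21 remains metathesis-active and differs clearly in polarity, ruthenium carbenes tolerate phenols, lactones and dialkyl peroxides, and benzoquinone suppresses hydride-induced alkene migration that would alter the chain length.

**Step 12**
Reactants: 22 dehydro-plakortolide F
Product: 23 plakortolide F
Conditions: KO2CN=NCO2K (excess, in portions), AcOH, MeOH/CH2Cl2, 0 °C→rt
Reagents that add atoms: none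
Why: Diimide reduction, in which HN=NH released by acid decarboxylation of the azodicarboxylate delivers two hydrogens in a concerted syn fashion to the non-polar C=C bond and leaves the O–O bond, lactone and arene untouched, unlike catalytic hydrogenation.

**Compound list**

1 | methyl pyruvate | CC(=O)C(=O)OC | starting material
2 | isobutene | CC(C)=C | starting material
3 | methyl (S)-2-hydroxy-2,4-dimethylpent-4-enoate | C=C(C)C[C@](C(=O)OC)(C)O | intermediate
4 | methyl (S)-2,4-dimethyl-2-(triethylsilyloxy)pent-4-enoate | C=C(C)C[C@](C(=O)OC)(C)O[Si](CC)(CC)CC | intermediate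
5 | diisobutylaluminium methyl hemiacetal from 4 (not isolated) | C=C(C)C[C@](C(OC)O[Al](CC(C)C)CC(C)C)(C)O[Si](CC)(CC)CC | intermediate
6 | (S)-2,4-dimethyl-2-(triethylsilyloxy)pent-4-enal | C=C(C)C[C@](C=O)(C)O[Si](CC)(CC)CC | intermediate
7 | methyl bis(2,2,2-trifluoroethyl)phosphonoacetate | COC(=O)CP(=O)(OCC(F)(F)F)OCC(F)(F)F | starting material
8 | methyl (2Z,4S)-4,6-dimethyl-4-(triethylsilyloxy)hepta-2,6-dienoate | C=C(C)C[C@](/C=C\C(=O)OC)(C)O[Si](CC)(CC)CC | intermediate
9 | methyl (2Z,4S)-4-hydroxy-4,6-dimethylhepta-2,6-dienoate (not isolated) | C=C(C)C[C@](/C=C\C(=O)OC)(C)O | intermediate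
10 | (S)-5-methyl-5-(2-methylallyl)furan-2(5H)-one | C=C(C)C[C@]1(C)OC(=O)C=C1 | intermediate
11 | carbonyl oxide of the side-chain methyl ketone (not isolated) | CC(=[O+][O-])C[C@]1(C)OC(=O)C=C1 | intermediate
12 | (5S)-5-(2-hydroperoxy-2-methoxypropyl)-5-methylfuran-2(5H)-one, both ketal epimers | COC(C)(OO)C[C@]1(C)OC(=O)C=C1 | intermediate
13 | (3S,4S)-6-methoxy-4,6-dimethyl-1,2-dioxane cis-fused to the γ-butyrolactone, both C6 epimers | COC1(C)C[C@]2(C)OC(=O)C[C@@H]2OO1 | intermediate
14 | allyltrimethylsilane | C=CC[Si](C)(C)C | starting material
15 | endocyclic peroxycarbenium ion O1=C6 of the dioxane lactone (not isolated) | CC=1C[C@]2(C)OC(=O)C[C@@H]2O[O+]=1 | intermediate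
16 | (3S,4S,6R)-6-allyl-4,6-dimethyl-1,2-dioxane cis-fused to the γ-butyrolactone | C[C@@]1(CC=C)C[C@]2(C)OC(=O)C[C@@H]2OO1 | intermediate
17 | 4-methoxyphenylmagnesium bromide | COc1ccc([Mg]Br)cc1 | starting material
18 | 8-bromo-1-octene | C=CCCCCCCBr | starting material
19 | 1-methoxy-4-(oct-7-en-1-yl)benzene | C=CCCCCCCc1ccc(OC)cc1 | intermediate
20 | sodium 4-(oct-7-en-1-yl)phenolate (not isolated) | C=CCCCCCCc1ccc([O-])cc1.[Na+] | intermediate
21 | 4-(oct-7-en-1-yl)phenol | C=CCCCCCCc1ccc(O)cc1 | intermediate
22 | dehydro-plakortolide F (C2′=C3′ alkene, E drawn) | C[C@@]1(C/C=C/CCCCCCc2ccc(O)cc2)C[C@]2(C)OC(=O)C[C@@H]2OO1 | intermediate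
23 | plakortolide F, (3S,4S,6R) | C[C@@]1(CCCCCCCCCc2ccc(O)cc2)C[C@]2(C)OC(=O)C[C@@H]2OO1 | target

**Step count**

Total step count: 12 (ten in the main line, two for the aryl-octene fragment).
Longest linear sequence: 10 steps (steps 1–8, 11 and 12, from methyl pyruvate).

**Steps most likely to fail**

**1. Step 8.**
- Lewis-acid-induced heterolysis of the O–O bond, endocyclic C6–O1 ionisation or proton loss from the cation may outrun allylation.
- Facial selectivity at C6 may be poor or reversed.

The fallback avoids a cation at C6. It sets out from 10 and returns to the route at 23. Commercial (4-bromophenoxy)(tert-butyl)dimethylsilane is converted with Mg in THF into [4-(tert-butyldimethylsilyloxy)phenyl]magnesium bromide F1. This is coupled with commercial 10-bromodec-1-ene (Li2CuCl4 cat., THF) to give tert-butyl[4-(dec-9-en-1-yl)phenoxy]dimethylsilane F2. Cross-metathesis of the 1,1-disubstituted alkene of 10 with F2 (second-generation Hoveyda–Grubbs catalyst, CH2Cl2, 40 °C) would give the trisubstituted-alkene butenolide F3.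

Mukaiyama–Isayama hydroperoxysilylation (Co(thd)2, thd = 2,2,6,6-tetramethylheptane-3,5-dionate, O2, Et3SiH, ClCH2CH2Cl) places the peroxide at the tertiary carbon and gives the triethylsilyl peroxide F4 as both C6 epimers. Bu4NF/AcOH in THF removes both silyl groups to give the tertiary hydroperoxide F5. Et2NH in CF3CH2OH, as in step 7, then closes the dioxane to 23 together with 6-epi-plakortolide F F6, which is removed by chromatography. The price is the absence of control at C6.

**2. Step 11.**
- The peroxide may destroy the ruthenium carbene.
- Homodimerisation may dominate.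
- Alkene migration before metathesis may give chain-shortened homologues that cannot be separated.

The fallback replaces metathesis by carbonyl olefination. It sets out from 16 and returns at 23. Ozonolysis of the allyl group (O3, CH2Cl2, −78 °C; Me2S) gives the C6 (2-oxoethyl) dioxane lactone F7.

Separately, 17 is coupled with an excess of commercial 1,7-dibromoheptane (Li2CuCl4 cat., THF) to give 1-(7-bromoheptyl)-4-methoxybenzene F8. BBr3 in CH2Cl2 frees 4-(7-bromoheptyl)phenol F9. PPh3 in MeCN at reflux gives [7-(4-hydroxyphenyl)heptyl]triphenylphosphonium bromide F10. Double deprotonation of F10 with NaN(SiMe3)2 (THF, −78 °C) and Wittig reaction with F7 should give the Z isomer of dehydro-plakortolide F F11. This is reduced under the conditions of step 12 to 23.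

**3. Step 6.**
- Over-oxidation may reach the butenolide alkene.
- The primary ozonide may split in the unwanted direction (ketone plus formaldehyde oxide).
- The hydroperoxide may decompose on concentration.

The fallback separates alkene cleavage from peroxide installation. It sets out from 10 and returns at 12. Ozonolysis in CH2Cl2 at −78 °C with Me2S work-up gives (S)-5-methyl-5-(2-oxopropyl)furan-2(5H)-one F12. Acid-catalysed peroxyketalisation with urea–hydrogen peroxide and Sc(OTf)3 (cat.) in MeOH then converts the ketone into 12, which enters step 7 unchanged.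

**Further compounds**

F1 | step 8 | [4-(tert-butyldimethylsilyloxy)phenyl]magnesium bromide | CC(C)(C)[Si](C)(C)Oc1ccc([Mg]Br)cc1
F2 | step 8 | tert-butyl[4-(dec-9-en-1-yl)phenoxy]dimethylsilane | C=CCCCCCCCCc1ccc(O[Si](C)(C)C(C)(C)C)cc1
F3 | step 8 | (5S)-5-{11-[4-(tert-butyldimethylsilyloxy)phenyl]-2-methylundec-2-en-1-yl}-5-methylfuran-2(5H)-one (alkene isomers) | CC(=CCCCCCCCCc1ccc(O[Si](C)(C)C(C)(C)C)cc1)C[C@]1(C)OC(=O)C=C1
F4 | step 8 | (5S)-5-{11-[4-(tert-butyldimethylsilyloxy)phenyl]-2-methyl-2-(triethylsilylperoxy)undecyl}-5-methylfuran-2(5H)-one (both C6 epimers) | CC(CCCCCCCCCc1ccc(O[Si](C)(C)C(C)(C)C)cc1)(OO[Si](CC)(CC)CC)C[C@]1(C)OC(=O)C=C1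
F5 | step 8 | (5S)-5-[2-hydroperoxy-11-(4-hydroxyphenyl)-2-methylundecyl]-5-methylfuran-2(5H)-one (both C6 epimers) | CC(CCCCCCCCCc1ccc(O)cc1)(OO)C[C@]1(C)OC(=O)C=C1
F6 | step 8 | 6-epi-plakortolide F, (3S,4S,6S) | C[C@]1(CCCCCCCCCc2ccc(O)cc2)C[C@]2(C)OC(=O)C[C@@H]2OO1
F7 | step 11 | (3S,4S,6S)-4,6-dimethyl-6-(2-oxoethyl)-1,2-dioxane cis-fused to the γ-butyrolactone | C[C@@]1(CC=O)C[C@]2(C)OC(=O)C[C@@H]2OO1
F8 | step 11 | 1-(7-bromoheptyl)-4-methoxybenzene | COc1ccc(CCCCCCCBr)cc1
F9 | step 11 | 4-(7-bromoheptyl)phenol | Oc1ccc(CCCCCCCBr)cc1
F10 | step 11 | [7-(4-hydroxyphenyl)heptyl]triphenylphosphonium bromide | Oc1ccc(CCCCCCC[P+](c2ccccc2)(c2ccccc2)c2ccccc2)cc1.[Br-]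
F11 | step 11 | (Z)-dehydro-plakortolide F | C[C@@]1(C/C=C\CCCCCCc2ccc(O)cc2)C[C@]2(C)OC(=O)C[C@@H]2OO1
F12 | step 6 | (S)-5-methyl-5-(2-oxopropyl)furan-2(5H)-one | CC(=O)C[C@]1(C)OC(=O)C=C1
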